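Remark on the chemistry: the target is achiral. Ring A is taken as the 2,4-dihydroxy-6-(2-oxoheptyl)benzoyl ring and ring B as the benzoic acid ring, each numbered from its carboxyl-bearing carbon C1 with the oxoheptyl chain on C6. Pyrone positions run O1, C2 (carbonyl) to C6.

## Structural features

The target is a depside without stereocentres: two 2,4-dioxygenated 6-(2-oxoheptyl)benzoic acid units are joined by one aryl ester between the carboxyl carbon of ring A and O4 of ring B. Ring B keeps a free carboxylic acid at C1, a free phenol at C2 and its own 2-oxoheptyl chain at C6, and ring A carries free phenols at C2 and C4. Each ring is a 1,2,3,5-tetrasubstituted benzene whose carboxyl carbon is flanked by an oxygen on one side and a CH2 group on the other, so acyl transfer and ester hydrolysis at these carbons are sterically slow. Three points are fragile: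
- the depside ester, which is cleaved by hydroxide, alkoxide or amines;
- the two ArCH2C(=O) ketones, each ortho to a carboxyl derivative and able to close through the enol oxygen to a 3-pentylisocoumarin under acid, base or carboxyl activation (on ring A this would expel ring B);
- the electron-rich salicylic acid of ring B, which can decarboxylate in hot acid.

The real difficulty is to build the contiguous oxygen/carboxyl/CH2 array with the ketone in latent form and to reach the esterification with exactly one free hydroxyl, O4 of ring B, although O2 and O4 of that ring are chemically similar. The key step exploits a direct atom mapping: C2 (with its oxygen), C1 (with the carboxyl) and C6 (with the side chain) of ring B correspond to C4, C5 and C6 of a 4-alkoxy-5-alkoxycarbonyl-6-alkyl-2-pyrone, ring B C3 to pyrone C3, and ring B C4 (with its oxygen) and C5 to the two carbons of a ketene acetal. O4 is thereby created as the only free phenol. Because both halves share one carbon skeleton, the arene made in this way can also be converted into the ring A acid.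

## Logic of the disconnections

21 to 20. The four O–CH2Ph bonds (three aryl ethers, one ester) are cut last. Hydrogenolysis is the one unmasking that is neutral enough to leave the depside ester and both ortho-keto carboxyl arrays untouched. The gain is that all phenols and the ring B acid stay capped to the end. The demand is that every hydroxyl protection in the route is benzyl and that nothing else reducible is present; the two ketones are not benzylic and should be inert.

20 to 19. The two ketone carbonyls are traced back to dioxolanes (two C–O bonds each). A free ArCH2C(=O) group next to an activated carboxyl would close to an isocoumarin, and an enolisable ketone would not survive the enolate, Mitsunobu and ketene acetal chemistry. The gain is a chain that is inert from step 2 to step 11. The demand is a hydrolysis mild enough not to trigger enol lactonisation onto the aryl ester; it is therefore placed before the hydrogenolysis, while no free acid or phenol is present.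

19 to 16 and 18. The depside ester is cut at the C(=O)–O bond between the ring A carboxyl carbon and O4 of ring B. It is the only bond between the halves and the most labile one, so it is made late. The gain is two fragments of identical carbon skeleton. The demand is that 16 offers one free hydroxyl only and that the doubly ortho-substituted acid 18 is activated without acid.

18 to 17 to 16. The ring A acid is traced to the same arene by cutting the acyl–O bond of its ester and the O4–CH2Ph bond. One arene synthesis then serves both rings, so no second ring construction is needed. The demand is a hydroxide cleavage of a hindered benzoate that leaves two benzyl ethers and the dioxolane alone.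

16 to 10 and 12 (key disconnection). Ring B is opened at C3–C4 and C5–C6. C4 with its oxygen and C5 go back to 12; C6, C1, C2 and C3 with their substituents go back to C6, C5, C4 and C3 of 10, whose C2 and O1 leave as CO2. The mapping was checked position by position and is consistent: the ester of 10 sits on C5 between the benzyloxy carbon C4 and the chain-bearing C6, as C1 of 16 sits between C2 and C6, and bonding of the acetal carbon to C3 puts the new hydroxyl para to the ester. The gain is that a tetrasubstituted arene is reduced to a pyrone with three contiguous substituents plus a two-carbon reagent, and that O4 arrives free while O2 is already benzylated. The demand is an inverse-electron-demand (4+2) addition on a pyrone that carries a donor at C4 and a fully substituted C6, with one regiochemistry. The design of 10 is kept because its three protecting groups fit the end game; what is changed is the way it is made and the excess of 12 used.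

12 to 11. One O–Si bond is cut (enolate O-silylation). The demand is O- over C-silylation and use of the freshly distilled reagent.

10 to 9 and 2. The O4–CH2Ph bond is cut. A free 4-hydroxypyrone is acidic and would consume 12, and benzyl fits the final hydrogenolysis. The demand is alkylation at O4 and not at the carbonyl oxygen or C3 of the ambident pyrone anion; a Mitsunobu reaction is chosen over a silver-salt alkylation, which can divert to the 2-alkoxy-4-pyrone isomer.

9 to 8, then 8 to 3 and 6 (through 7). First the lactone O1–C2 bond is cut, then the C5–C6 bond of the pyrone (an acyl C–C bond). The heterocycle is thereby reduced to the symmetric diester 3 and the acid 6. The demand is C- and not O-acylation and a single mode of ring closure; only the enol oxygen of the new ketone can reach an ester through a six-membered transition state.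

3 to 1 and 2; 6 to 5 to 4. Ester exchange on a commodity diester, and ketalisation followed by ester hydrolysis of a commercial keto ester.

## Other disconnections considered

Alternative 1: The cut is made in ring A at the two exocyclic bonds C1–C(carboxyl) and C6–CH2, both carbon substituents being delivered to adjacent carbons of an aryne.
- Forward key step: CsF would release the aryne from 3,5-bis(benzyloxy)-2-(trimethylsilyl)phenyl trifluoromethanesulfonate A2. The carbanion of dimethyl malonate A3 should add to the aryne carbon meta to the neighbouring benzyloxy group, the aryl anion should attack one ester carbonyl, and opening of the four-membered alkoxide would give the homophthalate methyl 2,4-bis(benzyloxy)-6-(2-methoxy-2-oxoethyl)benzoate A1.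
- In its favour: two C–C bonds form in one mild, fluoride-triggered step, the regiochemistry is dictated by the adjacent oxygen, and both ring A oxygens are already benzylated. Insertion of arynes into malonate C–C bonds is a known reaction class, so on precedent this alternative is the better of the two.
- Against it here: A1 carries an acetic ester arm and not the 2-oxoheptyl chain. The aliphatic ester would have to be hydrolysed selectively, activated, converted into the pentyl ketone and ketalised, and the aryl ester then saponified, which is at least as hindered as 17. A2 is not commercial and needs several steps from a 3,5-dioxygenated phenol. A1 does not help with ring B, whose O2 and O4 would arrive undifferentiated. The carbon skeleton of A1 is also the classical product of base-induced self-condensation of 1, so the aryne route spends its steps on A2 for a connectivity the oxoglutarate already contains.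
- Comparison: the structure mapping is less complete (carboxyl and CH2 are placed, the ketone is not). The mechanism is a polar stepwise insertion at ambient temperature instead of a thermal cycloaddition, which is an advantage for sensitive groups. The step economy is worse, because two arene syntheses or a late O2/O4 differentiation would be needed.

Alternative 2: Ring B is cut at C1–C6 and C2–C3 at the dihydroarene oxidation level.
- Forward key step: the anion of dibenzyl malonate A6 (KOtBu) would add to the beta carbon of (E)-5-(2-pentyl-1,3-dioxolan-2-yl)pent-3-en-2-one A5, and the methyl ketone enolate would then attack one malonate ester (Michael addition followed by Claisen ring closure). This gives benzyl 2,4-dioxo-6-[(2-pentyl-1,3-dioxolan-2-yl)methyl]cyclohexanecarboxylate A4 (racemic, trans), which would then be dehydrogenated to the resorcylate.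
- In its favour: this is the classical, well-precedented entry to 6-alkyl resorcylates and the reagents are cheap. After aromatisation both hydroxyls are free, so ring B could be acylated at its non-chelated O4 with no O-protection. On precedent, and on the number of operations from 5 to a usable ring B phenol (about four: reduction to the aldehyde, olefination, annulation, aromatisation), the alternative is the equal or the better of the chosen plan.
- Against it here: A5 has a CH2 group flanked by the enone and the ketal, so deconjugation and a beta-elimination that opens the dioxolane may compete under alkoxide. A4 must be oxidised to the arene (halogenation and dehydrohalogenation, or a quinone oxidant) in the presence of a ketal and a benzyl ester. Two stereocentres are created only to be erased.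
- Comparison: the chosen plan delivers ring B directly at the aromatic oxidation level with O2 and O4 differentiated and needs no oxidant. The alternative trades an untested cycloaddition for a known annulation followed by a delicate oxidation. The ring A acid would need the same benzylation and hindered ester cleavage in both plans.

Alternative 3: Ring A is cut at C1–C2 and C5–C6 and is built last, on a preformed ring B aryl alkynoate.
- Forward key step: 1,1-dimethoxy-3-(trimethylsilyloxy)buta-1,3-diene A9 would add across the triple bond of benzyl 2-methoxy-4-{[4-(2-pentyl-1,3-dioxolan-2-yl)but-2-ynoyl]oxy}-6-[(2-pentyl-1,3-dioxolan-2-yl)methyl]benzoate A8. Its CH2 terminus should bond to the alkyne carbon bearing the side chain and its acetal carbon to the carbon next to the ester. Loss of methanol and desilylation would give the depside A7, which carries a 4-hydroxyl and a 2-methoxyl on ring A, a 2-methoxyl on ring B, the benzyl ester and both dioxolanes.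
- In its favour: the depside ester is made from an unhindered alkynoic acid, so the acylation with a doubly ortho-substituted benzoic acid (step 11) is avoided; on this point the alternative is the better. Cycloaddition of 1,1-dialkoxy-3-silyloxybutadienes with alkynoates to 4-hydroxy-2-alkoxybenzoates is a known reaction class, so it is also better on precedent.
- Against it here: O2 of ring A and of ring B in A7 is a methyl ether, and two aryl methyl ethers would have to be cleaved at the end with a boron trihalide in the presence of the depside ester, the benzyl ester and the ketals. The propargylic CH2 of A8 lies between the alkyne and a ketal and may isomerise to the allenoate. The aryl alkynoate is a reactive acyl donor and Michael acceptor. Ring B still has to be made by a separate resorcylate synthesis.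
- Comparison: convergence is similar, and the mechanism is a normal-demand cycloaddition of a known kind instead of an untested inverse-demand one. The step economy is no better, because ring B is not addressed and a demethylation is added, whereas the chosen plan removes all protecting groups in one hydrogenolysis.

Key step: step 8

## Route

Step 1
Reactants: 1 dimethyl 3-oxopentanedioate; 2 benzyl alcohol
Product: 3 dibenzyl 3-oxopentanedioate
Conditions: 2 (2.5 equiv), DMAP (0.1 equiv), toluene, reflux, MeOH removed over 4 Å molecular sieves
Reagents that add atoms: none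
Why: DMAP-catalysed transesterification of a beta-keto ester, driven by removal of methanol; both ester groups of 1 are beta to the ketone and should exchange, and no other group is present.

Step 2
Reactants: 4 methyl 3-oxooctanoate
Product: 5 methyl 2-(2-pentyl-1,3-dioxolan-2-yl)acetate
Conditions: HOCH2CH2OH (3 equiv), p-TsOH·H2O (0.05 equiv), toluene, reflux, Dean–Stark
Reagents that add atoms: ethane-1,2-diol, OCCO
Why: Acid-catalysed ketalisation with azeotropic removal of water, standard for beta-keto esters; it masks the ketone for all later enolate, activation and cycloaddition chemistry.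

Step 3
Reactants: 5 methyl 2-(2-pentyl-1,3-dioxolan-2-yl)acetate
Product: 6 2-(2-pentyl-1,3-dioxolan-2-yl)acetic acid
Conditions: NaOH (1.5 equiv), MeOH–H2O, rt; then cold 1 M HCl to pH 3–4, immediate extraction
Reagents that add atoms: sodium hydroxide, [Na+].[OH-]
Why: Saponification of an unhindered methyl ester; the dioxolane is stable to base, and the short, cold acidification should avoid ketal hydrolysis and the decarboxylation that would follow it.

Step 4
Reactants: 6 2-(2-pentyl-1,3-dioxolan-2-yl)acetic acid; 3 dibenzyl 3-oxopentanedioate
Product: 8 dibenzyl 3-oxo-2-[(2-pentyl-1,3-dioxolan-2-yl)acetyl]pentanedioate, via acylimidazole 7 (not isolated)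
Conditions: 6, 1,1'-carbonyldiimidazole (CDI, 1.05 equiv), THF, rt; then added to 3, MgCl2 (1.2 equiv), Et3N (2.5 equiv), MeCN, 0 °C to rt; cold aq. citric acid work-up
Reagents that add atoms: none
Why: Acylimidazole formation followed by C-acylation of the magnesium chelate of a 1,3-dicarbonyl compound (soft enolisation with MgCl2/Et3N); chelation directs the acyl group to carbon, and since 3 is symmetric, mono-acylation can give only one product, which is held as an unreactive chelated enolate against a second acylation.

Step 5
Reactants: 8 dibenzyl 3-oxo-2-[(2-pentyl-1,3-dioxolan-2-yl)acetyl]pentanedioate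
Product: 9 benzyl 4-hydroxy-2-oxo-6-[(2-pentyl-1,3-dioxolan-2-yl)methyl]-2H-pyran-5-carboxylate
Conditions: DBU (1.5 equiv), toluene, 70 °C; then aq. NaH2PO4
Reagents that add atoms: none
Why: Base-mediated enol lactonisation (addition–elimination of the enolate oxygen of the new ketone at the distal ester), the known closure of 2-acyl-3-oxoglutarates to 4-hydroxy-2-pyrone-5-carboxylates; only this oxygen can reach an ester through a six-membered transition state, and the product is held as its unreactive pyronate salt until the buffered work-up.

Step 6
Reactants: 9 benzyl 4-hydroxy-2-oxo-6-[(2-pentyl-1,3-dioxolan-2-yl)methyl]-2H-pyran-5-carboxylate; 2 benzyl alcohol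
Product: 10 benzyl 4-(benzyloxy)-2-oxo-6-[(2-pentyl-1,3-dioxolan-2-yl)methyl]-2H-pyran-5-carboxylate
Conditions: 2 (1.2 equiv), PPh3 (1.3 equiv), DIAD (1.3 equiv), THF, 0 °C to rt
Reagents that add atoms: none
Why: Mitsunobu O-alkylation of an acidic 4-hydroxy-2-pyrone (a vinylogous carboxylic acid), a reaction type that alkylates O4; it is neutral, so the dioxolane is safe, and it avoids the O2- and C3-alkylation that ambident pyronate salts can give with benzyl halides.

Step 7
Reactants: 11 trimethylsilyl acetate
Product: 12 1,1-bis(trimethylsilyloxy)ethene
Conditions: LiN(iPr)2 (1.05 equiv), THF, −78 °C; Me3SiCl (1.1 equiv), −78 °C to rt; pentane, filtration, distillation under reduced pressure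
Reagents that add atoms: chlorotrimethylsilane, C[Si](C)(C)Cl
Why: Kinetic deprotonation of the silyl ester and O-silylation of the lithium enolate (ketene bis(silyl) acetal formation); low temperature and the hard silyl chloride favour O- over C-silylation, and the non-aqueous work-up protects the hydrolytically labile product.

Step 8
Reactants: 10 benzyl 4-(benzyloxy)-2-oxo-6-[(2-pentyl-1,3-dioxolan-2-yl)methyl]-2H-pyran-5-carboxylate; 12 1,1-bis(trimethylsilyloxy)ethene
Product: 16 benzyl 2-(benzyloxy)-4-hydroxy-6-[(2-pentyl-1,3-dioxolan-2-yl)methyl]benzoate, via bridged lactone cycloadduct 13 (not isolated), via cyclohexadiene 14 (not isolated), via aryl trimethylsilyl ether 15 (not isolated)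
Conditions: 12 (4 equiv, in two portions), toluene, sealed tube, 120 °C; then K2CO3 (cat.), MeOH–H2O, 0 °C
Reagents that add atoms: none
Why: Proposed new method: an inverse-electron-demand Diels–Alder reaction of the diene C3=C4–C5=C6 of 10 with the electron-rich alkene 12 has not been shown on a 4-alkoxy-6-alkyl-5-alkoxycarbonyl-2-pyrone, the closest known reaction type being the cycloaddition of 5-alkoxycarbonyl-2-pyrones (coumalates, isodehydroacetates) with ketene acetals or enamines followed by loss of CO2 and of alcohol or amine. The nucleophilic CH2 of 12 should bond first to C6, which is the beta carbon of the C5 ester and the vinylogous acceptor position of the lactone carbonyl, and the developing dioxy-stabilised cation should then be captured by C3, so the addition is expected to be a concerted but strongly asynchronous (4+2) process. Ring B is thereby closed by an intermolecular (4+2) cycloaddition that forms the ring B bonds C5–C6 and C3–C4 and gives the bridged lactone 13. 13 should lose CO2 by retro-(4+2) cycloreversion to the cyclohexadiene 14, which aromatises by 1,2-elimination of trimethylsilanol to 15, and the aryl silyl ether is hydrolysed on work-up to 16. The only stereocentres formed are the two bridgeheads of 13, which are fixed relative to each other by the bicycle, arise as a racemate and are erased on loss of CO2, so no stereocontrol is needed. The selectivity needed is regiochemical (hydroxyl para and not meta to the ester) and positional (attack at C6 and not at the benzyloxy-bearing C4), and both should follow from the polarisation of the diene by the C5 ester and the lactone carbonyl, C4 being deactivated by its own oxygen. The 4-benzyloxy donor and the substituted C6 will slow the addition, which is why an excess of 12 and prolonged heating are planned; the benzyl ester, benzyl ether and dioxolane are inert to these neutral conditions.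

Step 9
Reactants: 16 benzyl 2-(benzyloxy)-4-hydroxy-6-[(2-pentyl-1,3-dioxolan-2-yl)methyl]benzoate
Product: 17 benzyl 2,4-bis(benzyloxy)-6-[(2-pentyl-1,3-dioxolan-2-yl)methyl]benzoate
Conditions: BnBr (1.2 equiv), K2CO3 (2 equiv), DMF, rt (applied to about half of 16)
Reagents that add atoms: benzyl bromide, BrCc1ccccc1
Why: Williamson ether synthesis on the single, unhindered phenol of 16; the ester and the dioxolane are inert to carbonate.

Step 10
Reactants: 17 benzyl 2,4-bis(benzyloxy)-6-[(2-pentyl-1,3-dioxolan-2-yl)methyl]benzoate
Product: 18 2,4-bis(benzyloxy)-6-[(2-pentyl-1,3-dioxolan-2-yl)methyl]benzoic acid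
Conditions: KOH (10 equiv), DMSO–H2O (5:1), 80 °C; then cold 1 M HCl to pH 3–4, immediate extraction
Reagents that add atoms: potassium hydroxide, [K+].[OH-]
Why: Saponification of a doubly ortho-substituted benzoate with poorly solvated hydroxide in aqueous DMSO, the usual way to open hindered resorcylate esters; benzyl aryl ethers and the dioxolane are stable to base, and the product is kept as its carboxylate until a cold, brief acidification.

Step 11
Reactants: 18 2,4-bis(benzyloxy)-6-[(2-pentyl-1,3-dioxolan-2-yl)methyl]benzoic acid; 16 benzyl 2-(benzyloxy)-4-hydroxy-6-[(2-pentyl-1,3-dioxolan-2-yl)methyl]benzoate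
Product: 19 benzyl 2-(benzyloxy)-4-({2,4-bis(benzyloxy)-6-[(2-pentyl-1,3-dioxolan-2-yl)methyl]benzoyl}oxy)-6-[(2-pentyl-1,3-dioxolan-2-yl)methyl]benzoate
Conditions: EDC·HCl (1.5 equiv), DMAP (1.0 equiv), CH2Cl2, 0 °C to rt
Reagents that add atoms: none
Why: Steglich esterification (carbodiimide activation, acyl transfer through the acylpyridinium ion); 16 offers one unhindered hydroxyl only, the conditions are non-acidic so both dioxolanes survive, and the ketal on ring A prevents the activated acid from closing to an isocoumarin.

Step 12
Reactants: 19 benzyl 2-(benzyloxy)-4-({2,4-bis(benzyloxy)-6-[(2-pentyl-1,3-dioxolan-2-yl)methyl]benzoyl}oxy)-6-[(2-pentyl-1,3-dioxolan-2-yl)methyl]benzoate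
Product: 20 benzyl 2-(benzyloxy)-4-{[2,4-bis(benzyloxy)-6-(2-oxoheptyl)benzoyl]oxy}-6-(2-oxoheptyl)benzoate
Conditions: 1 M aq. HCl–THF (1:4), rt
Reagents that add atoms: water, O
Why: Acid-catalysed hydrolysis of two dialkyl ketone dioxolanes under dilute aqueous acid at ambient temperature, conditions under which benzyl and aryl esters are stable; it is done while every phenol and the ring B acid are still benzylated, so no free carboxyl or phenol is exposed to acid.

Step 13
Reactants: 20 benzyl 2-(benzyloxy)-4-{[2,4-bis(benzyloxy)-6-(2-oxoheptyl)benzoyl]oxy}-6-(2-oxoheptyl)benzoate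
Product: 21 2-hydroxy-4-{[2,4-dihydroxy-6-(2-oxoheptyl)benzoyl]oxy}-6-(2-oxoheptyl)benzoic acid
Conditions: H2 (1 atm), Pd/C (10%), EtOAc, rt
Reagents that add atoms: none
Why: Catalytic hydrogenolysis of three benzyl aryl ethers and one benzyl ester under neutral conditions; the depside ester and the two non-benzylic ketones should be inert, and filtration and evaporation give the target without exposure to acid or base.

## Compound list

1 | dimethyl 3-oxopentanedioate | COC(=O)CC(=O)CC(=O)OC | starting material
2 | benzyl alcohol | OCc1ccccc1 | starting material
3 | dibenzyl 3-oxopentanedioate | O=C(CC(=O)OCc1ccccc1)CC(=O)OCc1ccccc1 | intermediate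
4 | methyl 3-oxooctanoate | CCCCCC(=O)CC(=O)OC | starting material
5 | methyl 2-(2-pentyl-1,3-dioxolan-2-yl)acetate | CCCCCC1(CC(=O)OC)OCCO1 | intermediate
6 | 2-(2-pentyl-1,3-dioxolan-2-yl)acetic acid | CCCCCC1(CC(=O)O)OCCO1 | intermediate
7 | 1-(1H-imidazol-1-yl)-2-(2-pentyl-1,3-dioxolan-2-yl)ethan-1-one | CCCCCC1(CC(=O)n2ccnc2)OCCO1 | intermediate
8 | dibenzyl 3-oxo-2-[(2-pentyl-1,3-dioxolan-2-yl)acetyl]pentanedioate (C2 is stereolabile through enolisation, no configuration assigned) | CCCCCC1(CC(=O)C(C(=O)OCc2ccccc2)C(=O)CC(=O)OCc2ccccc2)OCCO1 | intermediate
9 | benzyl 4-hydroxy-2-oxo-6-[(2-pentyl-1,3-dioxolan-2-yl)methyl]-2H-pyran-5-carboxylate | O=C1C=C(O)C(C(=O)OCc2ccccc2)=C(CC2(CCCCC)OCCO2)O1 | intermediate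
10 | benzyl 4-(benzyloxy)-2-oxo-6-[(2-pentyl-1,3-dioxolan-2-yl)methyl]-2H-pyran-5-carboxylate | O=C1C=C(OCc2ccccc2)C(C(=O)OCc2ccccc2)=C(CC2(CCCCC)OCCO2)O1 | intermediate
11 | trimethylsilyl acetate | CC(=O)O[Si](C)(C)C | starting material
12 | 1,1-bis(trimethylsilyloxy)ethene | C=C(O[Si](C)(C)C)O[Si](C)(C)C | intermediate
13 | benzyl 5-(benzyloxy)-3-oxo-1-[(2-pentyl-1,3-dioxolan-2-yl)methyl]-8,8-bis(trimethylsilyloxy)-2-oxabicyclo[2.2.2]oct-5-ene-6-carboxylate (racemic, one enantiomer drawn; bridgeheads fixed relative to each other by the bicycle) | O=C1O[C@]2(CC3(CCCCC)OCCO3)CC(O[Si](C)(C)C)(O[Si](C)(C)C)[C@H]1C(OCc1ccccc1)=C2C(=O)OCc1ccccc1 | intermediate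
14 | benzyl 6-(benzyloxy)-2-[(2-pentyl-1,3-dioxolan-2-yl)methyl]-4,4-bis(trimethylsilyloxy)cyclohexa-1,5-diene-1-carboxylate | CCCCCC1(CC2=C(C(=O)OCc3ccccc3)C(OCc3ccccc3)=CC(O[Si](C)(C)C)(O[Si](C)(C)C)C2)OCCO1 | intermediate
15 | benzyl 2-(benzyloxy)-6-[(2-pentyl-1,3-dioxolan-2-yl)methyl]-4-(trimethylsilyloxy)benzoate | CCCCCC1(Cc2cc(O[Si](C)(C)C)cc(OCc3ccccc3)c2C(=O)OCc2ccccc2)OCCO1 | intermediate
16 | benzyl 2-(benzyloxy)-4-hydroxy-6-[(2-pentyl-1,3-dioxolan-2-yl)methyl]benzoate | CCCCCC1(Cc2cc(O)cc(OCc3ccccc3)c2C(=O)OCc2ccccc2)OCCO1 | intermediate
17 | benzyl 2,4-bis(benzyloxy)-6-[(2-pentyl-1,3-dioxolan-2-yl)methyl]benzoate | CCCCCC1(Cc2cc(OCc3ccccc3)cc(OCc3ccccc3)c2C(=O)OCc2ccccc2)OCCO1 | intermediate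
18 | 2,4-bis(benzyloxy)-6-[(2-pentyl-1,3-dioxolan-2-yl)methyl]benzoic acid | CCCCCC1(Cc2cc(OCc3ccccc3)cc(OCc3ccccc3)c2C(=O)O)OCCO1 | intermediate
19 | benzyl 2-(benzyloxy)-4-({2,4-bis(benzyloxy)-6-[(2-pentyl-1,3-dioxolan-2-yl)methyl]benzoyl}oxy)-6-[(2-pentyl-1,3-dioxolan-2-yl)methyl]benzoate | CCCCCC1(Cc2cc(OC(=O)c3c(OCc4ccccc4)cc(OCc4ccccc4)cc3CC3(CCCCC)OCCO3)cc(OCc3ccccc3)c2C(=O)OCc2ccccc2)OCCO1 | intermediate
20 | benzyl 2-(benzyloxy)-4-{[2,4-bis(benzyloxy)-6-(2-oxoheptyl)benzoyl]oxy}-6-(2-oxoheptyl)benzoate | CCCCCC(=O)Cc1cc(OC(=O)c2c(OCc3ccccc3)cc(OCc3ccccc3)cc2CC(=O)CCCCC)cc(OCc2ccccc2)c1C(=O)OCc1ccccc1 | intermediate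
21 | 2-hydroxy-4-{[2,4-dihydroxy-6-(2-oxoheptyl)benzoyl]oxy}-6-(2-oxoheptyl)benzoic acid | CCCCCC(=O)Cc1cc(OC(=O)c2c(O)cc(O)cc2CC(=O)CCCCC)cc(O)c1C(=O)O | target

## Step count and least certain steps

Total step count: 13. Longest linear sequence: 11 steps (steps 2, 3, 4, 5, 6, 8, 9, 10, 11, 12 and 13, from 4 to 21); steps 1 and 7 are side branches.

Step 8 (key step, proposed new method). The cycloaddition may be too slow, because the donor on C4 and a C5 ester twisted out of conjugation by its two neighbours lower the electrophilicity of C6. Thermal O-to-C silyl migration or hydrolysis of 12, or addition–elimination at C4 with loss of the benzyloxy group, could then outrun ring formation. The fallback uses known acylketene and aldol chemistry, sets out from 6 and comes back at 16.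
- Commercial 2,2,6-trimethyl-4H-1,3-dioxin-4-one is acetylated at its methyl group (LiN(SiMe3)2, THF, −78 °C; acetyl chloride) to 2,2-dimethyl-6-(2-oxopropyl)-4H-1,3-dioxin-4-one F1.
- The dianion of F1 (LiN(iPr)2, 2 equiv) is acylated at its terminal carbon by 7, made from 6 and CDI as in step 4, to give 6-[2,4-dioxo-5-(2-pentyl-1,3-dioxolan-2-yl)pentyl]-2,2-dimethyl-4H-1,3-dioxin-4-one F2.
- Heating F2 with 2 in toluene at 110 °C releases acetone and an acylketene, which is trapped as benzyl 3,5,7-trioxo-8-(2-pentyl-1,3-dioxolan-2-yl)octanoate F3.
- F3 is not isolated but cyclised by intramolecular aldol condensation of C2 onto the C7 carbonyl (Cs2CO3, then AcOH) to benzyl 2,4-dihydroxy-6-[(2-pentyl-1,3-dioxolan-2-yl)methyl]benzoate F4.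
- The non-chelated 4-hydroxyl is allylated (allyl bromide, K2CO3, acetone, rt) to benzyl 2-hydroxy-4-(prop-2-en-1-yloxy)-6-[(2-pentyl-1,3-dioxolan-2-yl)methyl]benzoate F5.
- The chelated 2-hydroxyl is benzylated (BnBr, K2CO3, DMF, 60 °C) to benzyl 2-(benzyloxy)-4-(prop-2-en-1-yloxy)-6-[(2-pentyl-1,3-dioxolan-2-yl)methyl]benzoate F6.
- The allyl ether is removed with zerovalent palladium (Pd(PPh3)4, morpholine, THF, rt) to return 16.

Step 4. O-acylation, a second acylation at the other CH2 group, or base-induced self-condensation of 3 may compete with C-acylation, because the imidazolide is only a modest electrophile. The fallback reverses the roles of the partners, sets out from 6 and comes back at 9. 7 (from 6 and CDI) is condensed with the magnesium salt of commercial monobenzyl malonate (MgCl2, Et3N, decarboxylative Claisen condensation) to benzyl 3-oxo-4-(2-pentyl-1,3-dioxolan-2-yl)butanoate F7. The magnesium enolate of F7 (MgCl2, pyridine, CH2Cl2) is C-acylated with commercial methyl 3-chloro-3-oxopropanoate to 1-benzyl 5-methyl 3-oxo-2-[(2-pentyl-1,3-dioxolan-2-yl)acetyl]pentanedioate F8. Under the conditions of step 5, F8 should close with loss of methanol to 9.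

Step 10. Attack of hydroxide at the doubly flanked carbonyl may be so slow that forcing conditions become necessary, with decarboxylation of the electron-rich acid on acidification as the likely loss. The fallback changes the bond that is broken from acyl–oxygen to alkyl–oxygen. It sets out from 17 and comes back at 18: NaSPh in DMF at 80 °C attacks the benzylic CH2 of the ester in an SN2 reaction, the carboxylate being a far better leaving group than the aryloxides of the benzyl ethers. No new compound lies on this path (F0).

Step 11. Acyl transfer from the hindered O-acylisourea may be slow, so that rearrangement to the N-acylurea consumes 18. The fallback separates activation from coupling, sets out from 18 and comes back at 19. 18 is converted with cyanuric fluoride and pyridine in CH2Cl2 into 2,4-bis(benzyloxy)-6-[(2-pentyl-1,3-dioxolan-2-yl)methyl]benzoyl fluoride F9, an isolable acyl donor with a very small leaving group. F9 is then treated with the sodium phenoxide of 16 (NaH, THF, 0 °C to rt) to give 19.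

Step 12. Acid-catalysed enol lactonisation of the freed ring A ketone onto the depside carbonyl, which would form an isocoumarin and expel the ring B phenol, or incomplete hydrolysis of the second dioxolane, may lower the return. The fallback inverts the order of the last two operations, sets out from 19 and comes back at 21. Hydrogenolysis of 19 (H2, Pd/C, EtOAc) gives 2-hydroxy-4-({2,4-dihydroxy-6-[(2-pentyl-1,3-dioxolan-2-yl)methyl]benzoyl}oxy)-6-[(2-pentyl-1,3-dioxolan-2-yl)methyl]benzoic acid F10, in which the ortho hydroxyl of ring A hydrogen-bonds to and deactivates the depside carbonyl. The dioxolanes of F10 are then hydrolysed in aqueous acetic acid–THF at rt to give 21.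

## Further compounds

F1 | step 8 | 2,2-dimethyl-6-(2-oxopropyl)-4H-1,3-dioxin-4-one | CC(=O)CC1=CC(=O)OC(C)(C)O1
F2 | step 8 | 6-[2,4-dioxo-5-(2-pentyl-1,3-dioxolan-2-yl)pentyl]-2,2-dimethyl-4H-1,3-dioxin-4-one | CCCCCC1(CC(=O)CC(=O)CC2=CC(=O)OC(C)(C)O2)OCCO1
F3 | step 8 | benzyl 3,5,7-trioxo-8-(2-pentyl-1,3-dioxolan-2-yl)octanoate | CCCCCC1(CC(=O)CC(=O)CC(=O)CC(=O)OCc2ccccc2)OCCO1
F4 | step 8 | benzyl 2,4-dihydroxy-6-[(2-pentyl-1,3-dioxolan-2-yl)methyl]benzoate | CCCCCC1(Cc2cc(O)cc(O)c2C(=O)OCc2ccccc2)OCCO1
F5 | step 8 | benzyl 2-hydroxy-4-(prop-2-en-1-yloxy)-6-[(2-pentyl-1,3-dioxolan-2-yl)methyl]benzoate | CCCCCC1(Cc2cc(OCC=C)cc(O)c2C(=O)OCc2ccccc2)OCCO1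
F6 | step 8 | benzyl 2-(benzyloxy)-4-(prop-2-en-1-yloxy)-6-[(2-pentyl-1,3-dioxolan-2-yl)methyl]benzoate | CCCCCC1(Cc2cc(OCC=C)cc(OCc3ccccc3)c2C(=O)OCc2ccccc2)OCCO1
F7 | step 4 | benzyl 3-oxo-4-(2-pentyl-1,3-dioxolan-2-yl)butanoate | CCCCCC1(CC(=O)CC(=O)OCc2ccccc2)OCCO1
F8 | step 4 | 1-benzyl 5-methyl 3-oxo-2-[(2-pentyl-1,3-dioxolan-2-yl)acetyl]pentanedioate | CCCCCC1(CC(=O)C(C(=O)OCc2ccccc2)C(=O)CC(=O)OC)OCCO1
F0 | step 10 | none | none
F9 | step 11 | 2,4-bis(benzyloxy)-6-[(2-pentyl-1,3-dioxolan-2-yl)methyl]benzoyl fluoride | CCCCCC1(Cc2cc(OCc3ccccc3)cc(OCc3ccccc3)c2C(=O)F)OCCO1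
F10 | step 12 | 2-hydroxy-4-({2,4-dihydroxy-6-[(2-pentyl-1,3-dioxolan-2-yl)methyl]benzoyl}oxy)-6-[(2-pentyl-1,3-dioxolan-2-yl)methyl]benzoic acid | CCCCCC1(Cc2cc(OC(=O)c3c(O)cc(O)cc3CC3(CCCCC)OCCO3)cc(O)c2C(=O)O)OCCO1
A1 | alternative 1 | methyl 2,4-bis(benzyloxy)-6-(2-methoxy-2-oxoethyl)benzoate | COC(=O)Cc1cc(OCc2ccccc2)cc(OCc2ccccc2)c1C(=O)OC
A2 | alternative 1 | 3,5-bis(benzyloxy)-2-(trimethylsilyl)phenyl trifluoromethanesulfonate | C[Si](C)(C)c1c(OS(=O)(=O)C(F)(F)F)cc(OCc2ccccc2)cc1OCc1ccccc1
A3 | alternative 1 | dimethyl malonate | COC(=O)CC(=O)OC
A4 | alternative 2 | benzyl 2,4-dioxo-6-[(2-pentyl-1,3-dioxolan-2-yl)methyl]cyclohexanecarboxylate (racemic, trans, one enantiomer drawn) | O=C1CC(=O)[C@@H](C(=O)OCc2ccccc2)[C@H](CC2(CCCCC)OCCO2)C1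
A5 | alternative 2 | (E)-5-(2-pentyl-1,3-dioxolan-2-yl)pent-3-en-2-one | CC(=O)/C=C/CC1(CCCCC)OCCO1
A6 | alternative 2 | dibenzyl malonate | O=C(CC(=O)OCc1ccccc1)OCc1ccccc1
A7 | alternative 3 | benzyl 4-({4-hydroxy-2-methoxy-6-[(2-pentyl-1,3-dioxolan-2-yl)methyl]benzoyl}oxy)-2-methoxy-6-[(2-pentyl-1,3-dioxolan-2-yl)methyl]benzoate | CCCCCC1(Cc2cc(O)cc(OC)c2C(=O)Oc2cc(OC)c(C(=O)OCc3ccccc3)c(CC3(CCCCC)OCCO3)c2)OCCO1
A8 | alternative 3 | benzyl 2-methoxy-4-{[4-(2-pentyl-1,3-dioxolan-2-yl)but-2-ynoyl]oxy}-6-[(2-pentyl-1,3-dioxolan-2-yl)methyl]benzoate | CCCCCC1(CC#CC(=O)Oc2cc(OC)c(C(=O)OCc3ccccc3)c(CC3(CCCCC)OCCO3)c2)OCCO1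
A9 | alternative 3 | 1,1-dimethoxy-3-(trimethylsilyloxy)buta-1,3-diene | C=C(O[Si](C)(C)C)C=C(OC)OC
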